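**Plan**
Ring A is a symmetric 4-acyl-2,6-dimethoxyphenol (C1 carries the acyl group, C4 the hydroxyl). Its C3–C4–C5 unit with all three ring oxygens corresponds to 1,3-dimethoxyacetone, and its C2–C1–C6 unit with the acyl carbon to an acylmalonaldehyde; this is what permits a [3+3] construction.
The retrosynthesis cuts C2–C3 and C5–C6 of ring A first, then the bond from the acyl carbon to C1 (enamine C-acylation), then the aryl ether C–O bond at the stereocentre.
Forward: the guaiacyl phenol is joined to a glycerate by Mitsunobu etherification, the derived acid chloride acylates 3-(dimethylamino)acrolein, ring A is then closed from this enaminal and 1,3-dimethoxyacetone, and two silyl ethers are removed last.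
The single stereocentre comes from methyl (R)-glycerate acetonide and is inverted once, in the Mitsunobu step, to the (S) configuration of the target; no later step breaks a bond to it.

Key step: step 7

Remark: TBS = tert-butyldimethylsilyl. The push–pull C=C of 10 is assumed to rotate freely, so no alkene geometry is assigned; the transient centres of 13 and 14 are left undefined because aromatisation removes them.

**Step 1**
Reactants: 1 dihydroconiferyl alcohol [4-(3-hydroxypropyl)-2-methoxyphenol]
Product: 2 4-[3-(TBS-oxy)propyl]-2-methoxyphenol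
Conditions: TBSCl (1.05 equiv), imidazole, CH2Cl2, 0 °C
Reagents that add atoms: tert-butyldimethylsilyl chloride (TBSCl), CC(C)(C)[Si](C)(C)Cl
Why: Corey-type silylation should be kinetically selective for the unhindered primary alcohol over the ortho-methoxy phenol, whose hydroxyl is hydrogen-bonded and less nucleophilic in CH2Cl2, so one equivalent of TBSCl should leave the phenol free.

**Step 2**
Reactants: 3 methyl (4R)-2,2-dimethyl-1,3-dioxolane-4-carboxylate
Product: 4 methyl (2R)-2,3-dihydroxypropanoate
Conditions: p-TsOH·H2O (cat.), MeOH, rt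
Reagents that add atoms: none
Why: Acid-catalysed transacetalisation (acetonide methanolysis) frees the diol while methanol as solvent keeps the methyl ester unchanged, and no bond to the stereocentre is touched.

**Step 3**
Reactants: 4 methyl (2R)-2,3-dihydroxypropanoate
Product: 5 methyl (2R)-2-hydroxy-3-(TBS-oxy)propanoate
Conditions: TBSCl (1.05 equiv), imidazole, CH2Cl2, 0 °C
Reagents that add atoms: tert-butyldimethylsilyl chloride (TBSCl), CC(C)(C)[Si](C)(C)Cl
Why: Silylation discriminates sterically between the primary hydroxyl and the secondary hydroxyl next to the ester, a standard regioselective monoprotection of a 1,2-diol.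

**Step 4**
Reactants: 5 methyl (2R)-2-hydroxy-3-(TBS-oxy)propanoate; 2 4-[3-(TBS-oxy)propyl]-2-methoxyphenol
Product: 6 methyl (2S)-2-{2-methoxy-4-[3-(TBS-oxy)propyl]phenoxy}-3-(TBS-oxy)propanoate
Conditions: PPh3, DIAD, THF, 0 °C → rt
Reagents that add atoms: none
Why: Mitsunobu etherification, in which the phenoxide (phenol pKa about 10) displaces the oxyphosphonium of the ester-activated secondary alcohol by SN2 with inversion, converting the (R) carbinol into the (S) aryl ether.

**Step 5**
Reactants: 6 methyl (2S)-2-{2-methoxy-4-[3-(TBS-oxy)propyl]phenoxy}-3-(TBS-oxy)propanoate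
Product: 7 (2S)-2-{2-methoxy-4-[3-(TBS-oxy)propyl]phenoxy}-3-(TBS-oxy)propanoic acid
Conditions: LiOH·H2O, THF/H2O, 0 °C; then 1 M HCl to pH 3, 0 °C
Reagents that add atoms: lithium hydroxide, [Li+].[OH-]
Why: Saponification (BAc2) at 0 °C should be faster than α-deprotonation of the ester, and the carboxylate formed is no longer acidic at C2, so neither epimerisation nor β-elimination of the silyloxy group is expected and the silyl ethers are tolerated.

**Step 6**
Reactants: 7 (2S)-2-{2-methoxy-4-[3-(TBS-oxy)propyl]phenoxy}-3-(TBS-oxy)propanoic acid; 8 (E)-3-(dimethylamino)acrolein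
Product: 10 (4S)-2-[(dimethylamino)methylidene]-4-{2-methoxy-4-[3-(TBS-oxy)propyl]phenoxy}-3-oxo-5-(TBS-oxy)pentanal, via acid chloride 9 (not isolated)
Conditions: 1-chloro-N,N,2-trimethylprop-1-en-1-amine (Ghosez reagent), 1,2-dichloroethane, 0 °C → rt; then 8, 2,6-di-tert-butyl-4-methylpyridine, 0 → 50 °C; aq. NaHCO3 work-up
Reagents that add atoms: none
Why: The Ghosez reagent should form chloride 9 without releasing HCl, and 9 then acylates the nucleophilic C2 of the push–pull enamine 8 in a Grohe-type enamine C-acylation, with the hindered non-nucleophilic pyridine trapping HCl without generating a ketene so that the (S) centre is retained.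

**Step 7**
Reactants: 10 (4S)-2-[(dimethylamino)methylidene]-4-{2-methoxy-4-[3-(TBS-oxy)propyl]phenoxy}-3-oxo-5-(TBS-oxy)pentanal; 11 1,3-dimethoxyacetone
Product: 15 (2S)-1-(4-hydroxy-3,5-dimethoxyphenyl)-2-{2-methoxy-4-[3-(TBS-oxy)propyl]phenoxy}-3-(TBS-oxy)propan-1-one, via pyrrolidine enamine 12 (not isolated), via open-chain adduct 13 (not isolated), via cyclic aldol 14 (not isolated)
Conditions: 11 (3 equiv), pyrrolidine (0.3 equiv), AcOH (0.3 equiv), MeCN, Ar, rt → 40 °C; pH 5 buffer work-up
Reagents that add atoms: none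
Why: Proposed new method: enamine 12, formed reversibly from 11 and pyrrolidinium acetate, should add to the aminomethylidene carbon of 10 (made more electrophilic by reversible iminium formation at the formyl group in the same buffer) and expel dimethylamine to give 13, after which the second α-carbon attacks the formyl carbon to give aldol 14; loss of water and enolisation then deliver phenol 15, and this aromatisation makes the sequence irreversible. The closest known reaction types are the [3+3] phenol syntheses from ketones and nitromalonaldehyde, 2-substituted vinamidinium salts or 3-formylchromones, together with amine-catalysed aldol chemistry of α-alkoxy ketones. Ring A closes in a 6-(enolendo)-exo-trig aldol step that forms C5–C6, C2–C3 having been made in the preceding addition–elimination. No stereocentre is created, because the methoxy- and hydroxyl-bearing centres of 13 and 14 vanish on aromatisation, and the existing (S) centre should survive since its C–H lies α to a vinylogous amide carbonyl in 10 and α to a para-phenoxide-conjugated ketone in 15 (the liberated dimethylamine ionises the phenol), with no base stronger than a secondary amine present. The selectivity required is attack at the two aldehyde-level carbons and not at the acyl carbonyl, which the substrate secures because that ketone is α-branched, conjugated with the amino group and far less electrophilic than the formyl or iminium termini, while enamine activation reaches only the unhindered ketone 11.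

**Step 8**
Reactants: 15 (2S)-1-(4-hydroxy-3,5-dimethoxyphenyl)-2-{2-methoxy-4-[3-(TBS-oxy)propyl]phenoxy}-3-(TBS-oxy)propan-1-one
Product: 16 (2S)-3-hydroxy-1-(4-hydroxy-3,5-dimethoxyphenyl)-2-[4-(3-hydroxypropyl)-2-methoxyphenoxy]propan-1-one (CNP0283847.1)
Conditions: HF·pyridine, THF/pyridine, 0 °C → rt
Reagents that add atoms: none
Why: Fluoride-mediated desilylation with buffered HF·pyridine cleaves both primary TBS ethers under non-basic conditions, so the α-aryloxy ketone should neither enolise nor undergo retro-aldol loss of formaldehyde.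

**Compound list**
1 | dihydroconiferyl alcohol, 4-(3-hydroxypropyl)-2-methoxyphenol | COc1cc(CCCO)ccc1O | starting material
2 | 4-[3-(TBS-oxy)propyl]-2-methoxyphenol | COc1cc(CCCO[Si](C)(C)C(C)(C)C)ccc1O | intermediate
3 | methyl (4R)-2,2-dimethyl-1,3-dioxolane-4-carboxylate | COC(=O)[C@H]1COC(C)(C)O1 | starting material
4 | methyl (2R)-2,3-dihydroxypropanoate | COC(=O)[C@H](O)CO | intermediate
5 | methyl (2R)-2-hydroxy-3-(TBS-oxy)propanoate | COC(=O)[C@H](O)CO[Si](C)(C)C(C)(C)C | intermediate
6 | methyl (2S)-2-{2-methoxy-4-[3-(TBS-oxy)propyl]phenoxy}-3-(TBS-oxy)propanoate | COC(=O)[C@@H](Oc1ccc(CCCO[Si](C)(C)C(C)(C)C)cc1OC)CO[Si](C)(C)C(C)(C)C | intermediate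
7 | (2S)-2-{2-methoxy-4-[3-(TBS-oxy)propyl]phenoxy}-3-(TBS-oxy)propanoic acid | OC(=O)[C@@H](Oc1ccc(CCCO[Si](C)(C)C(C)(C)C)cc1OC)CO[Si](C)(C)C(C)(C)C | intermediate
8 | (E)-3-(dimethylamino)acrolein | CN(C)/C=C/C=O | starting material
9 | (2S)-2-{2-methoxy-4-[3-(TBS-oxy)propyl]phenoxy}-3-(TBS-oxy)propanoyl chloride | ClC(=O)[C@@H](Oc1ccc(CCCO[Si](C)(C)C(C)(C)C)cc1OC)CO[Si](C)(C)C(C)(C)C | intermediate (not isolated)
10 | (4S)-2-[(dimethylamino)methylidene]-4-{2-methoxy-4-[3-(TBS-oxy)propyl]phenoxy}-3-oxo-5-(TBS-oxy)pentanal, alkene geometry not fixed | CN(C)C=C(C=O)C(=O)[C@H](CO[Si](C)(C)C(C)(C)C)Oc1ccc(CCCO[Si](C)(C)C(C)(C)C)cc1OC | intermediate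
11 | 1,3-dimethoxyacetone | COCC(=O)COC | starting material
12 | 1-(1,3-dimethoxyprop-1-en-2-yl)pyrrolidine | COC=C(COC)N1CCCC1 | intermediate (not isolated)
13 | 2-[(2S)-2-{2-methoxy-4-[3-(TBS-oxy)propyl]phenoxy}-3-(TBS-oxy)propanoyl]-4,6-dimethoxy-5-oxohex-2-enal, C4 and alkene geometry undefined | COCC(=O)C(OC)C=C(C=O)C(=O)[C@H](CO[Si](C)(C)C(C)(C)C)Oc1ccc(CCCO[Si](C)(C)C(C)(C)C)cc1OC | intermediate (not isolated)
14 | 5-hydroxy-2,6-dimethoxy-4-[(2S)-2-{2-methoxy-4-[3-(TBS-oxy)propyl]phenoxy}-3-(TBS-oxy)propanoyl]cyclohex-3-en-1-one, ring centres undefined | COC1C=C(C(=O)[C@H](CO[Si](C)(C)C(C)(C)C)Oc2ccc(CCCO[Si](C)(C)C(C)(C)C)cc2OC)C(O)C(OC)C1=O | intermediate (not isolated)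
15 | (2S)-1-(4-hydroxy-3,5-dimethoxyphenyl)-2-{2-methoxy-4-[3-(TBS-oxy)propyl]phenoxy}-3-(TBS-oxy)propan-1-one | COc1cc(CCCO[Si](C)(C)C(C)(C)C)ccc1O[C@@H](CO[Si](C)(C)C(C)(C)C)C(=O)c1cc(OC)c(O)c(OC)c1 | intermediate
16 | (2S)-3-hydroxy-1-(4-hydroxy-3,5-dimethoxyphenyl)-2-[4-(3-hydroxypropyl)-2-methoxyphenoxy]propan-1-one | COc1cc(CCCO)ccc1O[C@@H](CO)C(=O)c1cc(OC)c(O)c(OC)c1 | target

**Count**
Total steps: 8. Longest linear sequence: 7 steps (3 → 16, steps 2 to 8); step 1 is a one-step side branch.

**Steps most likely to fail**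

Step 7. The annulation may stall after the first C–C bond, with retro-Claisen loss of the formyl group from the open-chain stage. Deprotonation at C2 of the side chain may also compete, leading to epimerisation or β-elimination of the silyloxy group before ring closure. The fallback uses known chemistry and gives up the annulation. It sets out from ester 6, which Me(MeO)NH·HCl and i-PrMgCl (THF, −20 °C) should convert into the N-methoxy-N-methylamide F1. Commercial 4-bromo-2,6-dimethoxyphenol is silylated (TBSCl, imidazole, DMF) to (4-bromo-2,6-dimethoxyphenoxy)(tert-butyl)dimethylsilane F2. Bromine–lithium exchange on F2 (n-BuLi, THF, −78 °C) and addition of the aryllithium to F1 should give the tris-silyl aryl ketone F3 through the chelated Weinreb intermediate, without epimerisation. HF·pyridine under the conditions of step 8 then removes all three silyl groups, and the route is rejoined at 16.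

Step 6. Acylation at the oxygen of the vinylogous formamide, followed by self-condensation of the enaminal, may outrun C-acylation, and any ketene formation from the acid chloride would erode the configuration. The fallback sets out from acid chloride 9. Coupling with commercial (1,3-dioxolan-2-ylmethyl)magnesium bromide under Fe(acac)3 catalysis (THF, −78 °C) should give the β-keto acetal (3S)-1-(1,3-dioxolan-2-yl)-3-aryloxy-4-(TBS-oxy)butan-2-one F4. Aminomethylenation of its activated methylene with tert-butoxybis(dimethylamino)methane (toluene, 50 °C) gives the enaminone acetal F5. Its acetal is a vinylogous N,O-acetal and should hydrolyse under very mild acid (pH 5 buffer/THF or wet silica gel), returning to the route at 10.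

Step 4. Elimination from the oxyphosphonium intermediate, slow attack by the hindered guaiacol oxygen, or incomplete inversion would cost material or enantiopurity. The fallback sets out from 5, which Tf2O and 2,6-lutidine (CH2Cl2, −78 °C) convert into methyl (2R)-3-(TBS-oxy)-2-[(trifluoromethylsulfonyl)oxy]propanoate F6. SN2 displacement of the triflate by the potassium phenoxide of 2 (K2CO3, MeCN, 0 °C) proceeds with inversion and rejoins the route at 6.

**Further compounds**
F1 | step 7 | (2S)-N-methoxy-N-methyl-2-{2-methoxy-4-[3-(TBS-oxy)propyl]phenoxy}-3-(TBS-oxy)propanamide | CON(C)C(=O)[C@@H](Oc1ccc(CCCO[Si](C)(C)C(C)(C)C)cc1OC)CO[Si](C)(C)C(C)(C)C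
F2 | step 7 | (4-bromo-2,6-dimethoxyphenoxy)(tert-butyl)dimethylsilane | COc1cc(Br)cc(OC)c1O[Si](C)(C)C(C)(C)C
F3 | step 7 | (2S)-1-[3,5-dimethoxy-4-(TBS-oxy)phenyl]-2-{2-methoxy-4-[3-(TBS-oxy)propyl]phenoxy}-3-(TBS-oxy)propan-1-one | COc1cc(CCCO[Si](C)(C)C(C)(C)C)ccc1O[C@@H](CO[Si](C)(C)C(C)(C)C)C(=O)c1cc(OC)c(O[Si](C)(C)C(C)(C)C)c(OC)c1
F4 | step 6 | (3S)-1-(1,3-dioxolan-2-yl)-3-{2-methoxy-4-[3-(TBS-oxy)propyl]phenoxy}-4-(TBS-oxy)butan-2-one | O=C(CC1OCCO1)[C@H](CO[Si](C)(C)C(C)(C)C)Oc1ccc(CCCO[Si](C)(C)C(C)(C)C)cc1OC
F5 | step 6 | (4S)-1-(dimethylamino)-2-(1,3-dioxolan-2-yl)-4-{2-methoxy-4-[3-(TBS-oxy)propyl]phenoxy}-5-(TBS-oxy)pent-1-en-3-one | CN(C)C=C(C1OCCO1)C(=O)[C@H](CO[Si](C)(C)C(C)(C)C)Oc1ccc(CCCO[Si](C)(C)C(C)(C)C)cc1OC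
F6 | step 4 | methyl (2R)-3-(TBS-oxy)-2-[(trifluoromethylsulfonyl)oxy]propanoate | COC(=O)[C@H](OS(=O)(=O)C(F)(F)F)CO[Si](C)(C)C(C)(C)C
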